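**Retrosynthetic overview**

1. The quinone ring is numbered C1 (carbonyl next to the side-chain carbon), C2 (side chain), C3 (CH3), C4 (carbonyl), C5 and C6 (CH3). Last disconnection: the C5 and C6 methyl carbons are tied as a CH2–O–CH2 bridge at the hydroquinone level (phthalan hydroquinone 11) and the two ring oxygens are traded for C–B bonds (bis-boronate 10).
2. Key disconnection: the benzene ring of 10 falls apart into three alkyne units, the mirror-symmetric bis(boryl) 1,6-diyne 9 and the chain alkyne 6. One cobalt-mediated [2+2+2] forms C5–C6 (closing the bridge ring) together with C1–C2 and C3–C4 (closing the carbocycle).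
3. Enabling feature: the O=C4–C5(CH3)=C6(CH3)–C1=O half of the ring is locally mirror-symmetric (two adjacent methyl-bearing carbons flanked by the para carbonyl carbons). It therefore maps onto a symmetric tethered diyne and no regiochemistry has to be controlled; the C2(chain)=C3(CH3) half is simply a 2-alkyne.
4. Alkyne 6 comes from natural phytol: Sharpless epoxidation sets the tertiary carbinol, followed by hydride opening, oxetane formation and acetylide opening. Diyne 9 comes from dipropargyl ether in one step.
5. Ring order: the six-membered carbocycle (the only ring of the target) and the temporary five-membered ether ring form together in step 6; the ether ring is opened again in step 8.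

Key step: step 6

Remark: natural (E)-(7R,11R)-phytol of high geometric purity is assumed to be the purchased source of the two methyl-bearing chain stereocenters, since the Z isomer would lead to the epimeric carbinol.

**Route**

Step 1
Reactants: 1 (E)-(7R,11R)-phytol
Product: 2 [(2R,3R)-3-methyl-3-[(4R,8R)-4,8,12-trimethyltridecyl]oxiran-2-yl]methanol
Conditions: Ti(OiPr)4 (5 mol %), D-(−)-diisopropyl tartrate (6 mol %), t-BuOOH, 4 Å MS, CH2Cl2, −20 °C
Reagents that add atoms: tert-butyl hydroperoxide, CC(C)(C)OO
Why: Sharpless asymmetric epoxidation of an E-trisubstituted allylic alcohol; with the D-(−)-tartrate the titanium-bound peroxide should reach the alkene face that gives the (2R,3R)-epoxide, which fixes the future carbinol carbon as R while the two remote chain stereocenters are unchanged.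

Step 2
Reactants: 2 [(2R,3R)-3-methyl-3-[(4R,8R)-4,8,12-trimethyltridecyl]oxiran-2-yl]methanol
Product: 3 (3R,7R,11R)-3,7,11,15-tetramethylhexadecane-1,3-diol
Conditions: LiAlH4, THF, 0 °C → rt; H2O, aq NaOH
Reagents that add atoms: none
Why: Reductive opening of a 2,3-epoxy alcohol: hydride attacks in SN2 fashion at the less substituted C2, so the C3–O bond is untouched and C3 keeps its R configuration as the tertiary carbinol of a 1,3-diol.

Step 3
Reactants: 3 (3R,7R,11R)-3,7,11,15-tetramethylhexadecane-1,3-diol
Product: 5 (2R)-2-methyl-2-[(4R,8R)-4,8,12-trimethyltridecyl]oxetane, via monotosylate 4 (not isolated)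
Conditions: n-BuLi (1.0 equiv), THF, 0 °C; TsCl (1.0 equiv), 0 °C → rt; n-BuLi (1.1 equiv), 0 → 60 °C
Reagents that add atoms: none
Why: One-pot sulfonylation of the primary alkoxide followed by intramolecular Williamson etherification (4-exo-tet) by the tertiary alkoxide, helped by the gem-disubstitution; the stereocenter keeps its own C–O bond and hence its configuration.

Step 4
Reactants: 5 (2R)-2-methyl-2-[(4R,8R)-4,8,12-trimethyltridecyl]oxetane
Product: 6 (6R,10R,14R)-6,10,14,18-tetramethylnonadec-2-yn-6-ol
Conditions: 1-propynyllithium (3 equiv), BF3·OEt2 (3 equiv), THF, −78 °C; aq NH4Cl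
Reagents that add atoms: 1-propynyllithium, [Li]C#CC
Why: BF3-promoted SN2 ring opening of an oxetane by a lithium acetylide at the unsubstituted ring CH2, which installs the 2-alkyne terminus and frees the tertiary alcohol without breaking a bond to the stereocenter.

Step 5
Reactants: 7 dipropargyl ether (3-(prop-2-yn-1-yloxy)prop-1-yne)
Product: 9 2,2'-[oxybis(prop-1-yne-3,1-diyl)]bis(4,4,5,5-tetramethyl-1,3,2-dioxaborolane), via dilithium acetylide 8 (not isolated)
Conditions: n-BuLi (2.05 equiv), THF, −78 °C; iPrOBpin (2.2 equiv), −78 °C; HCl in Et2O (2.2 equiv), −78 °C → rt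
Reagents that add atoms: 2-isopropoxy-4,4,5,5-tetramethyl-1,3,2-dioxaborolane, CC(C)OB1OC(C)(C)C(C)(C)O1
Why: Deprotonation of both terminal alkynes, borylation of the acetylide with an alkoxyboronate and anhydrous acid treatment is the standard preparation of alkynyl pinacolboronates; the two boryl caps are the latent quinone oxygens.

Step 6
Reactants: 6 (6R,10R,14R)-6,10,14,18-tetramethylnonadec-2-yn-6-ol and 9 2,2'-[oxybis(prop-1-yne-3,1-diyl)]bis(4,4,5,5-tetramethyl-1,3,2-dioxaborolane)
Product: 10 (3R,7R,11R)-3,7,11,15-tetramethyl-1-[6-methyl-4,7-bis(4,4,5,5-tetramethyl-1,3,2-dioxaborolan-2-yl)-1,3-dihydro-2-benzofuran-5-yl]hexadecan-3-ol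
Conditions: CpCo(CO)2 (20 mol %), degassed o-xylene, 140 °C, hν (visible light), 9 (2 equiv) added slowly to 6
Reagents that add atoms: none
Why: The CpCo fragment (monovalent cobalt) binds the two alkyne units of diyne 9 and couples them oxidatively to a trivalent cobalt metallacycle, which forms the bond between the two CH2-bearing alkyne carbons (the future C5–C6 bond) and places both boryl groups next to cobalt; alkyne 6 then inserts and reductive elimination forms the two remaining ring bonds (C1–C2 and C3–C4) and releases the arene. The closest known reaction type is the cobalt-mediated [2+2+2] cocyclisation of α,ω-diynes with alkynes, which is established for alkynyl pinacolboronates and for crowded, fully substituted benzenes. Two rings close: the temporary dihydrofuran ring by the five-membered oxidative cyclisation of the 1,6-diyne, and the benzene ring by the metal-templated union of the three alkyne units. No stereocenter is formed, and the three existing ones lie far from the reacting alkyne and are not touched. The step needs chemoselectivity for cross-cyclisation over self-trimerisation of 9, which the boryl caps on both diyne termini and the slow addition should secure, and it needs no regiocontrol because 9 is mirror-symmetric, so either orientation of 6 gives the same product with the two borons para to each other.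

Step 7
Reactants: 10 (3R,7R,11R)-3,7,11,15-tetramethyl-1-[6-methyl-4,7-bis(4,4,5,5-tetramethyl-1,3,2-dioxaborolan-2-yl)-1,3-dihydro-2-benzofuran-5-yl]hexadecan-3-ol
Product: 11 phthalan hydroquinone (5-[(3R,7R,11R)-3-hydroxy-3,7,11,15-tetramethylhexadecyl]-6-methyl-1,3-dihydro-2-benzofuran-4,7-diol)
Conditions: Me3NO (4 equiv), THF, 65 °C, Ar; degassed aq NH4Cl; crude product kept under Ar and used directly
Reagents that add atoms: trimethylamine N-oxide, C[N+](C)(C)[O-]
Why: Oxidation of arylboronates by an amine N-oxide (attack of the N-oxide oxygen on boron, 1,2-shift of the aryl group from boron to oxygen, hydrolysis on work-up) puts oxygen exactly where boron stood; the non-basic, peroxide-free oxidant spares the benzylic ether and the tertiary alcohol, and air-free handling keeps the product at the hydroquinone level that step 8 needs.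

Step 8
Reactants: 11 phthalan hydroquinone (5-[(3R,7R,11R)-3-hydroxy-3,7,11,15-tetramethylhexadecyl]-6-methyl-1,3-dihydro-2-benzofuran-4,7-diol)
Product: 13 α-tocopherylquinone (2-[(3R,7R,11R)-3-hydroxy-3,7,11,15-tetramethylhexadecyl]-3,5,6-trimethylcyclohexa-2,5-diene-1,4-dione), via α-tocopherylhydroquinone 12 (not isolated)
Conditions: H2 (20 bar), 10% Pd/C, EtOAc, 80 °C; filter under Ar; Ag2O (1.5 equiv), Et2O, rt
Reagents that add atoms: none
Why: Catalytic hydrogenolysis of benzylic C–O bonds: in 11 each CH2–O bond is benzylic and ortho to a phenolic hydroxyl on an electron-rich ring, the arrangement in which hydroxymethyl and alkoxymethyl groups on tocopherol rings are hydrogenolysed to methyl groups, so both C–O bonds should be cut under neutral conditions that leave the tertiary alcohol alone and avoid acid-induced chroman closure; Ag2O then dehydrogenates hydroquinone 12 to the quinone without touching any stereocenter.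

**Compound list**

1 | (E)-(7R,11R)-phytol, (2E,7R,11R)-3,7,11,15-tetramethylhexadec-2-en-1-ol | OC/C=C(\C)CCC[C@H](C)CCC[C@H](C)CCCC(C)C | starting material
2 | [(2R,3R)-3-methyl-3-[(4R,8R)-4,8,12-trimethyltridecyl]oxiran-2-yl]methanol | OC[C@H]1O[C@]1(C)CCC[C@H](C)CCC[C@H](C)CCCC(C)C | intermediate
3 | (3R,7R,11R)-3,7,11,15-tetramethylhexadecane-1,3-diol | OCC[C@](C)(O)CCC[C@H](C)CCC[C@H](C)CCCC(C)C | intermediate
4 | (3R,7R,11R)-3-hydroxy-3,7,11,15-tetramethylhexadecyl 4-methylbenzenesulfonate (monotosylate) | Cc1ccc(cc1)S(=O)(=O)OCC[C@](C)(O)CCC[C@H](C)CCC[C@H](C)CCCC(C)C | intermediate (not isolated)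
5 | (2R)-2-methyl-2-[(4R,8R)-4,8,12-trimethyltridecyl]oxetane | C1C[C@](C)(O1)CCC[C@H](C)CCC[C@H](C)CCCC(C)C | intermediate
6 | (6R,10R,14R)-6,10,14,18-tetramethylnonadec-2-yn-6-ol | CC#CCC[C@](C)(O)CCC[C@H](C)CCC[C@H](C)CCCC(C)C | intermediate
7 | dipropargyl ether, 3-(prop-2-yn-1-yloxy)prop-1-yne | C#CCOCC#C | starting material
8 | dilithium acetylide of dipropargyl ether, 3,3'-oxybis(1-lithioprop-1-yne) | [Li]C#CCOCC#C[Li] | intermediate (not isolated)
9 | 2,2'-[oxybis(prop-1-yne-3,1-diyl)]bis(4,4,5,5-tetramethyl-1,3,2-dioxaborolane) | CC1(C)OB(C#CCOCC#CB2OC(C)(C)C(C)(C)O2)OC1(C)C | intermediate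
10 | (3R,7R,11R)-3,7,11,15-tetramethyl-1-[6-methyl-4,7-bis(4,4,5,5-tetramethyl-1,3,2-dioxaborolan-2-yl)-1,3-dihydro-2-benzofuran-5-yl]hexadecan-3-ol | Cc1c(CC[C@](C)(O)CCC[C@H](C)CCC[C@H](C)CCCC(C)C)c(B2OC(C)(C)C(C)(C)O2)c2COCc2c1B1OC(C)(C)C(C)(C)O1 | intermediate
11 | phthalan hydroquinone, 5-[(3R,7R,11R)-3-hydroxy-3,7,11,15-tetramethylhexadecyl]-6-methyl-1,3-dihydro-2-benzofuran-4,7-diol | Cc1c(CC[C@](C)(O)CCC[C@H](C)CCC[C@H](C)CCCC(C)C)c(O)c2COCc2c1O | intermediate
12 | α-tocopherylhydroquinone, 2-[(3R,7R,11R)-3-hydroxy-3,7,11,15-tetramethylhexadecyl]-3,5,6-trimethylbenzene-1,4-diol | Cc1c(C)c(O)c(CC[C@](C)(O)CCC[C@H](C)CCC[C@H](C)CCCC(C)C)c(C)c1O | intermediate (not isolated)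
13 | α-tocopherylquinone, 2-[(3R,7R,11R)-3-hydroxy-3,7,11,15-tetramethylhexadecyl]-3,5,6-trimethylcyclohexa-2,5-diene-1,4-dione | CC1=C(C)C(=O)C(CC[C@](C)(O)CCC[C@H](C)CCC[C@H](C)CCCC(C)C)=C(C)C1=O | target

**Step count**

Total step count: 8. Longest linear sequence: 7 steps (steps 1, 2, 3, 4, 6, 7 and 8).

**Steps most likely to fail**

1. Step 6. Insertion of the internal dialkyl alkyne into a metallacycle that carries a boryl group on each carbon next to cobalt may be too slow. The diyne could then oligomerise, the metallacycle could collapse to an inert cyclobutadiene complex, or the C–B bonds could be protonated at 140 °C. Fallback: boron would be brought in after the ring is made. The fallback sets out from 6 and the parent diyne 7 and returns at 10. Cocyclisation of 6 with the unhindered terminal diyne 7 ([Ir(cod)Cl]2/dppe or CpCo(CO)2, slow addition of 7) would give (3R,7R,11R)-3,7,11,15-tetramethyl-1-(6-methyl-1,3-dihydro-2-benzofuran-5-yl)hexadecan-3-ol F1, whose only two free ring positions are the para-related ones beside the ether CH2 groups. Buffered electrophilic bromination (Br2, NaOAc, CH2Cl2/AcOH, 0 °C, dark) would give (3R,7R,11R)-1-(4,7-dibromo-6-methyl-1,3-dihydro-2-benzofuran-5-yl)-3,7,11,15-tetramethylhexadecan-3-ol F2. A double Miyaura borylation suited to hindered aryl bromides (Pd(OAc)2/SPhos, B2pin2, KOAc, dioxane, 100 °C) would then return to 10.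

2. Step 8. Hydrogenolysis may stop after the first C–O cleavage because the crowded, fully substituted ring adsorbs poorly on palladium. Forcing it with heat or adventitious acid could induce cyclodehydration of the tertiary alcohol onto a hydroquinone oxygen. Fallback: the oxygen tether would be replaced by sulfur, which is removed by desulfurisation instead of hydrogenolysis. The fallback sets out from 6 and returns at 12. Purchased dipropargyl sulfide (C#CCSCC#C) would be deprotonated to the dilithium acetylide of dipropargyl sulfide F3 and borylated as in step 5 to 2,2'-[sulfanediylbis(prop-1-yne-3,1-diyl)]bis(4,4,5,5-tetramethyl-1,3,2-dioxaborolane) F4. Cocyclisation with 6 as in step 6 would give (3R,7R,11R)-3,7,11,15-tetramethyl-1-[6-methyl-4,7-bis(4,4,5,5-tetramethyl-1,3,2-dioxaborolan-2-yl)-1,3-dihydro-2-benzothiophen-5-yl]hexadecan-3-ol F5. Me3NO as in step 7, which does not oxidise the sulfide, would give the thia-hydroquinone 5-[(3R,7R,11R)-3-hydroxy-3,7,11,15-tetramethylhexadecyl]-6-methyl-1,3-dihydro-2-benzothiophene-4,7-diol F6. Raney Ni (excess, EtOH, reflux) would cleave both benzylic C–S bonds of this compound to give 12, which Ag2O oxidises to 13 as in step 8.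

3. Step 4. BF3 may ionise the tertiary C–O bond of the 2,2-disubstituted oxetane faster than the acetylide attacks the ring CH2, leading to elimination and loss of configuration. In step 3 the tertiary alkoxide may also fragment (Grob fragmentation) instead of closing the four-membered ring. Fallback: the oxetane would be avoided by protecting the carbinol. The fallback sets out from 3 and returns at 6. Selective tosylation of the primary hydroxyl (TsCl, pyridine, 0 °C) would give 4, isolated in this variant. Silylation of the tertiary hydroxyl (Et3SiOTf, 2,6-lutidine, CH2Cl2, −78 °C) would give (3R,7R,11R)-3,7,11,15-tetramethyl-3-(triethylsilyloxy)hexadecyl 4-methylbenzenesulfonate F7. SN2 displacement with 1-propynyllithium (THF/DMPU, 0 °C → rt) would give triethyl{[(6R,10R,14R)-6,10,14,18-tetramethylnonadec-2-yn-6-yl]oxy}silane F8, and Bu4NF (THF, rt) would return to 6.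

**Further compounds**

F1 | step 6 | (3R,7R,11R)-3,7,11,15-tetramethyl-1-(6-methyl-1,3-dihydro-2-benzofuran-5-yl)hexadecan-3-ol | Cc1cc2COCc2cc1CC[C@](C)(O)CCC[C@H](C)CCC[C@H](C)CCCC(C)C
F2 | step 6 | (3R,7R,11R)-1-(4,7-dibromo-6-methyl-1,3-dihydro-2-benzofuran-5-yl)-3,7,11,15-tetramethylhexadecan-3-ol | Cc1c(Br)c2COCc2c(Br)c1CC[C@](C)(O)CCC[C@H](C)CCC[C@H](C)CCCC(C)C
F3 | step 8 | dilithium acetylide of dipropargyl sulfide, 3,3'-sulfanediylbis(1-lithioprop-1-yne) | [Li]C#CCSCC#C[Li]
F4 | step 8 | 2,2'-[sulfanediylbis(prop-1-yne-3,1-diyl)]bis(4,4,5,5-tetramethyl-1,3,2-dioxaborolane) | CC1(C)OB(C#CCSCC#CB2OC(C)(C)C(C)(C)O2)OC1(C)C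
F5 | step 8 | (3R,7R,11R)-3,7,11,15-tetramethyl-1-[6-methyl-4,7-bis(4,4,5,5-tetramethyl-1,3,2-dioxaborolan-2-yl)-1,3-dihydro-2-benzothiophen-5-yl]hexadecan-3-ol | Cc1c(CC[C@](C)(O)CCC[C@H](C)CCC[C@H](C)CCCC(C)C)c(B2OC(C)(C)C(C)(C)O2)c2CSCc2c1B1OC(C)(C)C(C)(C)O1
F6 | step 8 | 5-[(3R,7R,11R)-3-hydroxy-3,7,11,15-tetramethylhexadecyl]-6-methyl-1,3-dihydro-2-benzothiophene-4,7-diol | Cc1c(CC[C@](C)(O)CCC[C@H](C)CCC[C@H](C)CCCC(C)C)c(O)c2CSCc2c1O
F7 | step 4 | (3R,7R,11R)-3,7,11,15-tetramethyl-3-(triethylsilyloxy)hexadecyl 4-methylbenzenesulfonate | Cc1ccc(cc1)S(=O)(=O)OCC[C@](C)(O[Si](CC)(CC)CC)CCC[C@H](C)CCC[C@H](C)CCCC(C)C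
F8 | step 4 | triethyl{[(6R,10R,14R)-6,10,14,18-tetramethylnonadec-2-yn-6-yl]oxy}silane | CC#CCC[C@](C)(O[Si](CC)(CC)CC)CCC[C@H](C)CCC[C@H](C)CCCC(C)C
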